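A ratio carries this flask. If each substrate falls in proportion to itself on the same catalyst, dividing one rate by the other removes time, and ln([left-handed substrate]/charge) over ln([right-handed substrate]/charge) stays constant.

common to all: precatalyst 99 µM; added ligand 0.46 mM
- epsilon: left-handed substrate 5 mM; right-handed substrate 5 mM; partner 30 mM; run made earlier
- gamma: left-handed substrate 20 mM; right-handed substrate 20 mM; partner 30 mM; run made earlier
- flask: left-handed substrate 10 mM; right-handed substrate 10 mM; partner 30.0 mM; time 3.0 min

- epsilon (time / min: left-handed substrate / %, right-handed substrate / %, left-handed product / %): 0.167: 48, 50, 1; 0.333: 47, 49, 4; 0.667: 38, 47, 9; 1.00: 40, 47, 12; 1.33: 34, 48, 21; 2.00: 26, 48, 21; 2.50: 24, 45, 28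
- gamma (time / min: left-handed substrate / %, right-handed substrate / %, left-handed product / %): 0.167: 51, 49, 0; 0.333: 46, 50, 5; 0.667: 40, 48, 7; 1.00: 40, 49, 12; 1.33: 37, 46, 15; 2.00: 32, 51, 18; 2.50: 26, 46, 25

(standard deviation of a reading: 2 percentage points)

- part of the left-handed substrate and right-handed substrate charged together that has reacted at 3.0 min
- excess of left-handed product over right-handed product in the product at 3.0 min
- excess of right-handed substrate over left-handed substrate among what is left of the two at 3.0 min

- free catalyst is single-handed; left-handed substrate and right-handed substrate are mirror images of each other, charged as a racemate, each of them at the stated concentration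
- an excess is below zero if the other one leads

1. I need two numbers: the rate constant of the left-handed substrate, and that ratio. At 2.50 min the two runs read nearly alike, though charged at 5 mM and 20 mM, so I average them.

2. The left-handed substrate has lost 25 percentage points and the right-handed 4.5 points, against a scatter of 2 points. So the rate constant is firm and the ratio soft.

3. The rate constant is 0.277 min⁻¹, so 43.5 % of the left-handed charge remains at 3.0 min.

4. The ratio moves the product excess eP: a trial value of 3.67 gives 47.2 %, one of 14.7 gives 82.3 %.

5. My selectivity factor, the ratio of those logarithms, left-handed over right-handed, is 7.35. Then 89.3 % of the right-handed charge remains, so I commit to a reacted part c of 33.6 %, eP 68.2 % and a substrate excess eS of 34.5 %.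

6. The forecast gives c 32 %, eP 75 % and eS 35 %, on a factor different from mine: “selectivity is about 9, though poorly defined”.

7. The flask gives c 31.6 %, eP 76.1 %, eS 35.2 %.

    partner + free catalyst → spent catalyst (k = 1.19 L mol⁻¹ s⁻¹)
    partner + catalyst intermediate A → free catalyst + left-handed product (k = 446 L mol⁻¹ s⁻¹)
    free catalyst + right-handed substrate ⇌ catalyst intermediate B (K = 41.0 L mol⁻¹, k = 5800 L mol⁻¹ s⁻¹)
    partner + catalyst intermediate B → free catalyst + right-handed product (k = 168 L mol⁻¹ s⁻¹)
    free catalyst + added ligand ⇌ idle complex, settled at all times (K = 88000 L mol⁻¹)
    free catalyst + left-handed substrate ⇌ catalyst intermediate A (K = 160 L mol⁻¹, k = 62400 L mol⁻¹ s⁻¹)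
    partner + precatalyst → free catalyst + spent reagent (k = 5.38 L mol⁻¹ s⁻¹)

The flask's rests at 3.0 min, 44 % of the left-handed charge and 92 % of the right-handed, make the ratio 10.4, against my 7.35. The neighbouring flask with 0.25 mM of precatalyst reacts further, keeping 8.4 % of the left-handed charge and 79 % of the right-handed, and the same division gives 10.4, close to the flask's. There c is 56.4 % and eP 62.3 %.

The earlier runs and the new flask are calculated on assumed constants, noise included.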